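**Retrosynthetic overview**

1. Target 16 ← global hydrogenolysis of hexabenzyl ether 15; pyran ring F of the lower unit (O1–C2 bond, C2 and C3) ← Z-alkene 13 by a one-flask Shi epoxidation / fluoride-triggered 6-endo epoxide opening.
2. Enabling feature: in ring F, O1 sits on C8a of ring D ortho to C4a, C4 is a bare CH2 and C2 is benzylic to catechol ring E; the 2,3-cis pair is therefore the anti adduct (epoxide O at C3, phenol O1 at C2) of a (Z)-C2=C3 olefin in a 2-(3-arylallyl)phenol.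
3. Interflavan bond C4 (ring C)–C6 (ring D) ← Friedel–Crafts union of 4-alkoxyflavan 11 with the arene of alkyne 7 (para to OTIPS, 3,4-trans by attack anti to the 3-OH); the TIPS group is temporary and leaves in the key step.
4. Ring C of 11 ← the same epoxidation/cyclisation on the monomeric Z-alkene 8, then DDQ oxidation at C4; both halves come from one propyne 7, built from aldehydes 1 and 3.
5. Ring order: rings A, B, D and E are bought as arenes; ring C is closed in step 6; ring F is closed last, in step 10.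

Key step: step 10

Assumption: the target is read as a 2,3-cis-3,4-trans (2S,3S,4R) upper unit joined through C4 to C6 of a 2,3-cis (2S,3S) lower unit (two ent-epifisetinidol units); the upper C4 descriptor is S in the O-benzylated intermediates only through a priority change; the Shi oxazolidinone ketone is made separately from D-glucose and is taken to give the R benzylic epoxide carbon, as with cis-β-methylstyrene.

**Route**

Step 1
Reactants: 1 3,4-bis(benzyloxy)benzaldehyde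
Product: 2 4-ethynyl-1,2-bis(benzyloxy)benzene
Conditions: dimethyl (1-diazo-2-oxopropyl)phosphonate, K2CO3, MeOH, rt
Reagents that add atoms: dimethyl (1-diazo-2-oxopropyl)phosphonate (Ohira–Bestmann reagent), CC(=O)C(=[N+]=[N-])P(=O)(OC)OC
Why: Seyferth–Gilbert homologation in its Ohira–Bestmann form should turn the aryl aldehyde into the terminal alkyne under mild base that leaves benzyl ethers untouched.

Step 2
Reactants: 3 4-(benzyloxy)-2-hydroxybenzaldehyde
Product: 4 4-(benzyloxy)-2-(triisopropylsilyloxy)benzaldehyde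
Conditions: TIPSCl, imidazole, DMF, rt
Reagents that add atoms: chlorotriisopropylsilane (TIPSCl), CC(C)[Si](Cl)(C(C)C)C(C)C
Why: Standard phenol silylation; the bulky silyl ether should resist O-to-O migration in step 3, shield the carbon between the two oxygens in step 8 and serve as the fluoride trigger in steps 6 and 10.

Step 3
Reactants: 2 4-ethynyl-1,2-bis(benzyloxy)benzene; 4 4-(benzyloxy)-2-(triisopropylsilyloxy)benzaldehyde
Product: 6 rac-1-[4-(benzyloxy)-2-(triisopropylsilyloxy)phenyl]-3-[3,4-bis(benzyloxy)phenyl]prop-2-yn-1-ol, via lithium acetylide 5 (not isolated)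
Conditions: n-BuLi, THF, −78 °C; then 4, −78 °C; AcOH quench at −78 °C
Reagents that add atoms: none
Why: 1,2-Addition of a lithium acetylide to an aryl aldehyde, with a cold acidic quench to prevent silyl migration; the carbinol centre is racemic and is erased in step 4.

Step 4
Reactants: 6 rac-1-[4-(benzyloxy)-2-(triisopropylsilyloxy)phenyl]-3-[3,4-bis(benzyloxy)phenyl]prop-2-yn-1-ol
Product: 7 {5-(benzyloxy)-2-[3-(3,4-bis(benzyloxy)phenyl)prop-2-yn-1-yl]phenoxy}triisopropylsilane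
Conditions: Et3SiH, CF3CO2H, CH2Cl2, −40 °C
Reagents that add atoms: none
Why: Ionic hydrogenation: the 2,4-dioxygenated benzylic/propargylic cation should form readily and take hydride at the benzylic carbon, keeping the alkyne conjugated to ring B, while the aryl silyl ether and benzyl ethers survive cold acid.

Step 5
Reactants: 7 {5-(benzyloxy)-2-[3-(3,4-bis(benzyloxy)phenyl)prop-2-yn-1-yl]phenoxy}triisopropylsilane
Product: 8 {5-(benzyloxy)-2-[(2Z)-3-(3,4-bis(benzyloxy)phenyl)prop-2-en-1-yl]phenoxy}triisopropylsilane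
Conditions: H2 (1 atm), Pd/CaCO3 poisoned with Pb(OAc)2 (Lindlar catalyst), quinoline, EtOAc, rt
Reagents that add atoms: none
Why: Lindlar semihydrogenation delivers H2 syn to give the Z-olefin, and poisoned palladium should not cleave benzyl ethers.

Step 6
Reactants: 8 {5-(benzyloxy)-2-[(2Z)-3-(3,4-bis(benzyloxy)phenyl)prop-2-en-1-yl]phenoxy}triisopropylsilane
Product: 10 (2S,3S)-7-(benzyloxy)-2-[3,4-bis(benzyloxy)phenyl]chroman-3-ol, via cis-epoxide 9 (not isolated)
Conditions: Shi oxazolidinone ketone (D-glucose series, N-4-tolyl, 0.3 equiv), Oxone (2KHSO5·KHSO4·K2SO4), K2CO3, Bu4NHSO4, DME/CH2(OMe)2/aq. buffer, −10 °C; then crude epoxide, Bu4NF, AcOH, THF, 0 °C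
Reagents that add atoms: potassium peroxymonosulfate (active salt of Oxone), [K+].[O-]S(=O)(=O)OO
Why: Shi epoxidation of the cis-β-substituted styrene should give the (2R,3S)-epoxide under catalyst control, and the unmasked phenol then opens it 6-endo at the benzylic carbon with inversion, which sets C2 (S) and C3 (S) of ring C as a 2,3-cis pair (the key step rehearsed on the monomer).

Step 7
Reactants: 10 (2S,3S)-7-(benzyloxy)-2-[3,4-bis(benzyloxy)phenyl]chroman-3-ol
Product: 11 (2S,3S,4R)-7-(benzyloxy)-2-[3,4-bis(benzyloxy)phenyl]-4-(2-ethoxyethoxy)chroman-3-ol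
Conditions: DDQ, 2-ethoxyethanol, CH2Cl2, rt
Reagents that add atoms: 2-ethoxyethanol, CCOCCO
Why: DDQ benzylic oxidation: hydride abstraction at C4 (benzylic to the 2,4-dioxygenated ring A) gives a quinone-methide-type cation that the alcohol should trap anti to the 3-OH (3,4-trans); this centre is replaced in step 8.

Step 8
Reactants: 11 (2S,3S,4R)-7-(benzyloxy)-2-[3,4-bis(benzyloxy)phenyl]-4-(2-ethoxyethoxy)chroman-3-ol; 7 {5-(benzyloxy)-2-[3-(3,4-bis(benzyloxy)phenyl)prop-2-yn-1-yl]phenoxy}triisopropylsilane (3 equiv)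
Product: 12 (2S,3S,4S)-7-(benzyloxy)-2-[3,4-bis(benzyloxy)phenyl]-4-{2-(benzyloxy)-5-[3-(3,4-bis(benzyloxy)phenyl)prop-2-yn-1-yl]-4-(triisopropylsilyloxy)phenyl}chroman-3-ol
Conditions: TMSOTf (cat.), CH2Cl2, −78 to −40 °C, slow addition of 11
Reagents that add atoms: none
Why: Friedel–Crafts flavan-4-yl arylation as used for proanthocyanidin assembly: the C4 cation should be attacked by the arene of 7 at the carbon para to OTIPS and ortho to OBn (the silyl group shields the carbon between the oxygens), from the face anti to the 3-OH of the 2,3-cis ring C, which sets C4 as 3,4-trans.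

Step 9
Reactants: 12 (2S,3S,4S)-7-(benzyloxy)-2-[3,4-bis(benzyloxy)phenyl]-4-{2-(benzyloxy)-5-[3-(3,4-bis(benzyloxy)phenyl)prop-2-yn-1-yl]-4-(triisopropylsilyloxy)phenyl}chroman-3-ol
Product: 13 (2S,3S,4S)-7-(benzyloxy)-2-[3,4-bis(benzyloxy)phenyl]-4-{2-(benzyloxy)-5-[(2Z)-3-(3,4-bis(benzyloxy)phenyl)prop-2-en-1-yl]-4-(triisopropylsilyloxy)phenyl}chroman-3-ol
Conditions: H2 (1 atm), Pd/CaCO3 poisoned with Pb(OAc)2 (Lindlar catalyst), quinoline, EtOAc, rt
Reagents that add atoms: none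
Why: Lindlar semihydrogenation as in step 5 should give the Z-olefin whose geometry the key step translates into the 2,3-cis relationship.

Step 10
Reactants: 13 (2S,3S,4S)-7-(benzyloxy)-2-[3,4-bis(benzyloxy)phenyl]-4-{2-(benzyloxy)-5-[(2Z)-3-(3,4-bis(benzyloxy)phenyl)prop-2-en-1-yl]-4-(triisopropylsilyloxy)phenyl}chroman-3-ol
Product: 15 (2S,3S,4S)-7-(benzyloxy)-4-[(2S,3S)-7-(benzyloxy)-2-(3,4-bis(benzyloxy)phenyl)-3-hydroxychroman-6-yl]-2-[3,4-bis(benzyloxy)phenyl]chroman-3-ol, via cis-epoxide 14 (not isolated)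
Conditions: Shi oxazolidinone ketone (D-glucose series, N-4-tolyl, 0.3 equiv), Oxone (2KHSO5·KHSO4·K2SO4), K2CO3, Bu4NHSO4, DME/CH2(OMe)2/aq. buffer, −10 °C; then crude epoxide, Bu4NF, AcOH, THF, 0 °C
Reagents that add atoms: potassium peroxymonosulfate (active salt of Oxone), [K+].[O-]S(=O)(=O)OO
Why: The chiral dioxirane formed from the ketone and KHSO5 should transfer oxygen to the electron-rich Z-styrenyl olefin through a concerted, stereospecific spiro transition state to give cis-epoxide 14, and fluoride then unmasks the ring D phenol, whose oxygen opens the epoxide at the benzylic carbon anti to the leaving oxygen. The closest known reaction types are the Shi epoxidation of cis-β-substituted styrenes with oxazolidinone ketones and the phenol–epoxide cyclisation of 2-(3-aryloxiranylmethyl)phenols to flavan-3-ols. Ring F closes by 6-endo-tet formation of the O1–C2 bond. C3 (S) is set by the catalyst-controlled face of oxygen transfer (olefin aryl group stacked over the oxazolidinone), and C2 (S) follows from it by SN2 inversion, so the Z geometry becomes the 2,3-cis pair. The step needs 6-endo rather than 5-exo attack and inversion without ionisation: the 3,4-bis(benzyloxy)phenyl group makes C2 the more electrophilic carbon, and cold, buffered, aprotic conditions should keep the opening concerted. The TIPS ether protects the phenol during oxidation, the remote upper unit is not expected to disturb reagent control, and the secondary 3-OH of ring C should be inert to the dioxirane at this temperature.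

Step 11
Reactants: 15 (2S,3S,4S)-7-(benzyloxy)-4-[(2S,3S)-7-(benzyloxy)-2-(3,4-bis(benzyloxy)phenyl)-3-hydroxychroman-6-yl]-2-[3,4-bis(benzyloxy)phenyl]chroman-3-ol
Product: 16 (2S,3S,4R)-2-(3,4-dihydroxyphenyl)-4-[(2S,3S)-2-(3,4-dihydroxyphenyl)-3,7-dihydroxychroman-6-yl]chroman-3,7-diol
Conditions: H2 (1 atm), Pd(OH)2/C, THF/MeOH, rt
Reagents that add atoms: none
Why: Hydrogenolysis of the six aryl benzyl ethers, under which the ring C–O bonds at C2 and the interflavan C–C bond of benzylated flavan-3-ol oligomers are known to survive; no stereocentre is touched.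

**Compound list**

1 | 3,4-bis(benzyloxy)benzaldehyde | O=Cc1ccc(OCc2ccccc2)c(OCc2ccccc2)c1 | starting material
2 | 4-ethynyl-1,2-bis(benzyloxy)benzene | C#Cc1ccc(OCc2ccccc2)c(OCc2ccccc2)c1 | intermediate
3 | 4-(benzyloxy)-2-hydroxybenzaldehyde | O=Cc1ccc(OCc2ccccc2)cc1O | starting material
4 | 4-(benzyloxy)-2-(triisopropylsilyloxy)benzaldehyde | O=Cc1ccc(OCc2ccccc2)cc1O[Si](C(C)C)(C(C)C)C(C)C | intermediate
5 | lithium [3,4-bis(benzyloxy)phenyl]acetylide | [Li]C#Cc1ccc(OCc2ccccc2)c(OCc2ccccc2)c1 | intermediate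
6 | rac-1-[4-(benzyloxy)-2-(triisopropylsilyloxy)phenyl]-3-[3,4-bis(benzyloxy)phenyl]prop-2-yn-1-ol | OC(C#Cc1ccc(OCc2ccccc2)c(OCc2ccccc2)c1)c1ccc(OCc2ccccc2)cc1O[Si](C(C)C)(C(C)C)C(C)C | intermediate
7 | {5-(benzyloxy)-2-[3-(3,4-bis(benzyloxy)phenyl)prop-2-yn-1-yl]phenoxy}triisopropylsilane | C(C#Cc1ccc(OCc2ccccc2)c(OCc2ccccc2)c1)c1ccc(OCc2ccccc2)cc1O[Si](C(C)C)(C(C)C)C(C)C | intermediate
8 | {5-(benzyloxy)-2-[(2Z)-3-(3,4-bis(benzyloxy)phenyl)prop-2-en-1-yl]phenoxy}triisopropylsilane | C(/C=C\c1ccc(OCc2ccccc2)c(OCc2ccccc2)c1)c1ccc(OCc2ccccc2)cc1O[Si](C(C)C)(C(C)C)C(C)C | intermediate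
9 | (2R,3S)-2-[3,4-bis(benzyloxy)phenyl]-3-{[4-(benzyloxy)-2-(triisopropylsilyloxy)phenyl]methyl}oxirane (cis-epoxide) | C(c1ccc(OCc2ccccc2)cc1O[Si](C(C)C)(C(C)C)C(C)C)[C@@H]1O[C@@H]1c1ccc(OCc2ccccc2)c(OCc2ccccc2)c1 | intermediate
10 | (2S,3S)-7-(benzyloxy)-2-[3,4-bis(benzyloxy)phenyl]chroman-3-ol | C(c1ccccc1)Oc1ccc2c(c1)O[C@@H](c1ccc(OCc3ccccc3)c(OCc3ccccc3)c1)[C@@H](O)C2 | intermediate
11 | (2S,3S,4R)-7-(benzyloxy)-2-[3,4-bis(benzyloxy)phenyl]-4-(2-ethoxyethoxy)chroman-3-ol | C(c1ccccc1)Oc1ccc2c(c1)O[C@@H](c1ccc(OCc3ccccc3)c(OCc3ccccc3)c1)[C@@H](O)[C@@H]2OCCOCC | intermediate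
12 | (2S,3S,4S)-7-(benzyloxy)-2-[3,4-bis(benzyloxy)phenyl]-4-{2-(benzyloxy)-5-[3-(3,4-bis(benzyloxy)phenyl)prop-2-yn-1-yl]-4-(triisopropylsilyloxy)phenyl}chroman-3-ol | C(c1ccccc1)Oc1ccc2c(c1)O[C@@H](c1ccc(OCc3ccccc3)c(OCc3ccccc3)c1)[C@@H](O)[C@@H]2c1cc(CC#Cc3ccc(OCc4ccccc4)c(OCc4ccccc4)c3)c(O[Si](C(C)C)(C(C)C)C(C)C)cc1OCc1ccccc1 | intermediate
13 | (2S,3S,4S)-7-(benzyloxy)-2-[3,4-bis(benzyloxy)phenyl]-4-{2-(benzyloxy)-5-[(2Z)-3-(3,4-bis(benzyloxy)phenyl)prop-2-en-1-yl]-4-(triisopropylsilyloxy)phenyl}chroman-3-ol | C(c1ccccc1)Oc1ccc2c(c1)O[C@@H](c1ccc(OCc3ccccc3)c(OCc3ccccc3)c1)[C@@H](O)[C@@H]2c1cc(C/C=C\c3ccc(OCc4ccccc4)c(OCc4ccccc4)c3)c(O[Si](C(C)C)(C(C)C)C(C)C)cc1OCc1ccccc1 | intermediate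
14 | (2S,3S,4S)-7-(benzyloxy)-2-[3,4-bis(benzyloxy)phenyl]-4-{2-(benzyloxy)-5-{[(2S,3R)-3-(3,4-bis(benzyloxy)phenyl)oxiran-2-yl]methyl}-4-(triisopropylsilyloxy)phenyl}chroman-3-ol (cis-epoxide) | C(c1ccccc1)Oc1ccc2c(c1)O[C@@H](c1ccc(OCc3ccccc3)c(OCc3ccccc3)c1)[C@@H](O)[C@@H]2c1cc(C[C@@H]3O[C@@H]3c3ccc(OCc4ccccc4)c(OCc4ccccc4)c3)c(O[Si](C(C)C)(C(C)C)C(C)C)cc1OCc1ccccc1 | intermediate
15 | (2S,3S,4S)-7-(benzyloxy)-4-[(2S,3S)-7-(benzyloxy)-2-(3,4-bis(benzyloxy)phenyl)-3-hydroxychroman-6-yl]-2-[3,4-bis(benzyloxy)phenyl]chroman-3-ol | C(c1ccccc1)Oc1ccc2c(c1)O[C@@H](c1ccc(OCc3ccccc3)c(OCc3ccccc3)c1)[C@@H](O)[C@@H]2c1cc2c(cc1OCc1ccccc1)O[C@@H](c1ccc(OCc3ccccc3)c(OCc3ccccc3)c1)[C@@H](O)C2 | intermediate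
16 | (2S,3S,4R)-2-(3,4-dihydroxyphenyl)-4-[(2S,3S)-2-(3,4-dihydroxyphenyl)-3,7-dihydroxychroman-6-yl]chroman-3,7-diol (CNP0187520.4) | Oc1ccc2c(c1)O[C@@H](c1ccc(O)c(O)c1)[C@@H](O)[C@@H]2c1cc2c(cc1O)O[C@@H](c1ccc(O)c(O)c1)[C@@H](O)C2 | target

**Step count and risks**

Total step count: 11. Longest linear sequence: 10 steps (1 → 2 → 6 → 7 → 8 → 10 → 11 → 12 → 13 → 15 → 16).

Steps most likely to fail:

1. Step 10. The electron-rich benzylic epoxide may ionise before or during ring closure, which would erode inversion at C2 and leak to the 2,3-trans ring; attack at C3 (5-exo) or hydrolysis of the epoxide in the aqueous oxidant may also compete. The fallback sets out from 13 and comes back to the route at 16. It moves the stereochemical burden to a trans ring closure, on which concerted and ionised pathways converge, followed by inversion at C3. Isomerisation of the olefin with PdCl2(MeCN)2 (cat.) in CH2Cl2 should give the E isomer of 13 F1. NaH/BnBr in DMF should then cap the ring C hydroxyl as the ring C 3-O-benzyl ether of F1 F2, so that it survives the later oxidation. Shi epoxidation with the D-fructose-derived ketone (the standard catalyst for trans-olefins) and Oxone should give the (R,R)-trans-epoxide of F2 F3. Bu4NF/AcOH should close ring F to the 2,3-trans (2S,3R) alcohol F4. Dess–Martin periodinane should give the ring F 3-ketone F5, and LiBH(s-Bu)3 in THF at −78 °C should deliver hydride anti to the C2 aryl group to give the ring C 3-O-benzyl ether of 15 F6. Hydrogenolysis over Pd(OH)2/C as in step 11 should then give 16.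

2. Step 8. The silyl-ether arene of 7 may be too weak a nucleophile, so that self-condensation of the C4 cation with ring A of a second molecule of 11, or attack on the alkyne, takes over. The fallback sets out from 7 and comes back at 12. It uses a stronger, free-phenol nucleophile and restores the silyl ether afterwards. Bu4NF/AcOH in THF should give 5-(benzyloxy)-2-[3-(3,4-bis(benzyloxy)phenyl)prop-2-yn-1-yl]phenol F7. Its position para to the free hydroxyl should couple with 11 under BF3·OEt2 in CH2Cl2 at low temperature to give the desilylated analogue of 12 F8. TIPSCl/imidazole in DMF should then silylate the phenol selectively (the hindered ring C hydroxyl staying free) to give 12.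

3. Step 7. Hydride abstraction by DDQ may occur at C2 (benzylic to ring B and alpha to O1) instead of C4, leading to ring C opening or over-oxidation. The fallback sets out from 6 and comes back at 12. It carries the C4 oxygen from the aldehyde instead of installing it by C–H oxidation. Ag2O/MeI should give the rac-propargylic methyl ether of 6 F9, and Lindlar reduction the Z-allylic methyl ether F10. The epoxidation/fluoride sequence of step 6 should pass through the cis-epoxide of F10 F11 to give (2S,3S)-7-(benzyloxy)-2-[3,4-bis(benzyloxy)phenyl]-4-methoxychroman-3-ol as a C4 epimer mixture F12. Both epimers ionise to the same cation, so F12 would replace 11 in step 8 and give 12.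

**Further compounds**

F1 | step 10 | E isomer of 13 | C(c1ccccc1)Oc1ccc2c(c1)O[C@@H](c1ccc(OCc3ccccc3)c(OCc3ccccc3)c1)[C@@H](O)[C@@H]2c1cc(C/C=C/c3ccc(OCc4ccccc4)c(OCc4ccccc4)c3)c(O[Si](C(C)C)(C(C)C)C(C)C)cc1OCc1ccccc1
F2 | step 10 | ring C 3-O-benzyl ether of F1 | C(c1ccccc1)Oc1ccc2c(c1)O[C@@H](c1ccc(OCc3ccccc3)c(OCc3ccccc3)c1)[C@@H](OCc1ccccc1)[C@@H]2c1cc(C/C=C/c3ccc(OCc4ccccc4)c(OCc4ccccc4)c3)c(O[Si](C(C)C)(C(C)C)C(C)C)cc1OCc1ccccc1
F3 | step 10 | (R,R)-trans-epoxide of F2 | C(c1ccccc1)Oc1ccc2c(c1)O[C@@H](c1ccc(OCc3ccccc3)c(OCc3ccccc3)c1)[C@@H](OCc1ccccc1)[C@@H]2c1cc(C[C@H]3O[C@@H]3c3ccc(OCc4ccccc4)c(OCc4ccccc4)c3)c(O[Si](C(C)C)(C(C)C)C(C)C)cc1OCc1ccccc1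
F4 | step 10 | ring C 3-O-benzyl dimer with 2,3-trans (2S,3R) ring F | C(c1ccccc1)Oc1ccc2c(c1)O[C@@H](c1ccc(OCc3ccccc3)c(OCc3ccccc3)c1)[C@@H](OCc1ccccc1)[C@@H]2c1cc2c(cc1OCc1ccccc1)O[C@@H](c1ccc(OCc3ccccc3)c(OCc3ccccc3)c1)[C@H](O)C2
F5 | step 10 | ring F 3-ketone of F4 (lower C2 S) | C(c1ccccc1)Oc1ccc2c(c1)O[C@@H](c1ccc(OCc3ccccc3)c(OCc3ccccc3)c1)[C@@H](OCc1ccccc1)[C@@H]2c1cc2c(cc1OCc1ccccc1)O[C@@H](c1ccc(OCc3ccccc3)c(OCc3ccccc3)c1)C(=O)C2
F6 | step 10 | ring C 3-O-benzyl ether of 15 | C(c1ccccc1)Oc1ccc2c(c1)O[C@@H](c1ccc(OCc3ccccc3)c(OCc3ccccc3)c1)[C@@H](OCc1ccccc1)[C@@H]2c1cc2c(cc1OCc1ccccc1)O[C@@H](c1ccc(OCc3ccccc3)c(OCc3ccccc3)c1)[C@@H](O)C2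
F7 | step 8 | 5-(benzyloxy)-2-[3-(3,4-bis(benzyloxy)phenyl)prop-2-yn-1-yl]phenol | Oc1cc(OCc2ccccc2)ccc1CC#Cc1ccc(OCc2ccccc2)c(OCc2ccccc2)c1
F8 | step 8 | desilylated analogue of 12 (free ring D phenol) | C(c1ccccc1)Oc1ccc2c(c1)O[C@@H](c1ccc(OCc3ccccc3)c(OCc3ccccc3)c1)[C@@H](O)[C@@H]2c1cc(CC#Cc3ccc(OCc4ccccc4)c(OCc4ccccc4)c3)c(O)cc1OCc1ccccc1
F9 | step 7 | rac-{5-(benzyloxy)-2-[3-(3,4-bis(benzyloxy)phenyl)-1-methoxyprop-2-yn-1-yl]phenoxy}triisopropylsilane | COC(C#Cc1ccc(OCc2ccccc2)c(OCc2ccccc2)c1)c1ccc(OCc2ccccc2)cc1O[Si](C(C)C)(C(C)C)C(C)C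
F10 | step 7 | rac-{5-(benzyloxy)-2-[(2Z)-3-(3,4-bis(benzyloxy)phenyl)-1-methoxyprop-2-en-1-yl]phenoxy}triisopropylsilane | COC(/C=C\c1ccc(OCc2ccccc2)c(OCc2ccccc2)c1)c1ccc(OCc2ccccc2)cc1O[Si](C(C)C)(C(C)C)C(C)C
F11 | step 7 | cis-epoxide of F10 (benzylic carbon R, both epimers at the methoxy carbon) | COC([C@@H]1O[C@@H]1c1ccc(OCc2ccccc2)c(OCc2ccccc2)c1)c1ccc(OCc2ccccc2)cc1O[Si](C(C)C)(C(C)C)C(C)C
F12 | step 7 | (2S,3S)-7-(benzyloxy)-2-[3,4-bis(benzyloxy)phenyl]-4-methoxychroman-3-ol (C4 epimer mixture) | C(c1ccccc1)Oc1ccc2c(c1)O[C@@H](c1ccc(OCc3ccccc3)c(OCc3ccccc3)c1)[C@@H](O)C2OC
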